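**Plan**

- Retrosynthesis: first cut the aryl–CH2 bond C7′–C1′ (B-alkyl Suzuki) to give a 4-methylene-oxolane and an aryl bromide carrying the threo β-O-4 chain; then cut the oxolane at O1–C5 and C2–C3 (Pd-trimethylenemethane [3+2]) to O-silyl vanillin and an ester-bearing allyl carbonate; the side chain is cut at C7″–C8″ (aldol) and at ArO–CH2.
- Enabling feature: oxolane C4 bears two CH2 arms, ring C5 (on O1) and benzylic C7′ (on the guaiacyl ring), so C5–C4–C7′ is a latent 2-substituted allyl unit with interchangeable termini; C3 bears C9, which at ester level makes C3 the carbanionic end of a trimethylenemethane (TMM).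
- Forward: the oxolane is made first (C2–C3, then ring-closing O1–C5), leaving C4=C7′ as an exocyclic methylene; ester to CH2OH to TBS ether; the side-chain bromide is built by a glycolate aldol; the halves are joined at C7′–aryl by hydroboration/Suzuki coupling; global desilylation ends the route.
- Stereochemistry: C2 from the chiral Pd–phosphoramidite catalyst; C3 trans to aryl (ring-closure transition state, epimerisable α-ester); C4 from hydroboration anti to the C3 arm (3,4-cis, as the target requires); C7″/C8″ (R,R, threo) from the (S)-4-benzyloxazolidinone auxiliary.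

Key step: step 4

Assumption: the enantiomer of the phosphoramidite ligand L* that delivers the (2S) oxolane is used; if the sense of induction proves opposite, ent-L* is taken.

Locants used below: oxolane O1, C2 (aryl), C3 (CH2OH arm = C9), C4, C5; C7′ = benzylic CH2 on C4; C7″ = side-chain carbinol carbon, C8″ = aryloxy-bearing carbon.

**Step 1**
Reactants: 1 vanillin (4-hydroxy-3-methoxybenzaldehyde)
Product: 2 3-methoxy-4-[(triisopropylsilyl)oxy]benzaldehyde
Conditions: TIPSCl, imidazole, DMF, rt
Reagents that add atoms: triisopropylsilyl chloride, CC(C)[Si](Cl)(C(C)C)C(C)C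
Why: Phenol silylation (silyl ether formation) should be clean, and the TIPS aryl ether is chosen to survive DIBAL-H, the boron aldol and the aqueous-base Suzuki coupling; no stereocentre is formed.

**Step 2**
Reactants: 3 monomethyl itaconate (4-methoxy-2-methylidene-4-oxobutanoic acid)
Product: 5 methyl 3-(hydroxymethyl)but-3-enoate, via mixed isobutyl carbonic anhydride 4 (not isolated)
Conditions: i-BuOCOCl, N-methylmorpholine, THF, −15 °C; then NaBH4, H2O, −15 → 0 °C
Reagents that add atoms: none
Why: Only the free acid is activated as the mixed carbonic anhydride, which borohydride should reduce to the allylic alcohol at low temperature (mixed-anhydride acid-to-alcohol reduction) without touching the methyl ester or the 1,1-disubstituted alkene; the crude alcohol is carried on at once to avoid lactonisation.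

**Step 3**
Reactants: 5 methyl 3-(hydroxymethyl)but-3-enoate
Product: 6 methyl 3-{[(tert-butoxycarbonyl)oxy]methyl}but-3-enoate
Conditions: Boc2O, DMAP (cat.), CH2Cl2, 0 °C → rt
Reagents that add atoms: di-tert-butyl dicarbonate, CC(C)(C)OC(=O)OC(=O)OC(C)(C)C
Why: DMAP-catalysed O-acylation of the primary allylic alcohol should give the tert-butyl carbonate, an ionisable group that releases its own base (tert-butoxide) on reaction with Pd(0).

**Step 4**
Reactants: 2 3-methoxy-4-[(triisopropylsilyl)oxy]benzaldehyde; 6 methyl 3-{[(tert-butoxycarbonyl)oxy]methyl}but-3-enoate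
Product: 7 methyl (2S,3S)-2-{3-methoxy-4-[(triisopropylsilyl)oxy]phenyl}-4-methylideneoxolane-3-carboxylate (2,3-trans)
Conditions: Pd2(dba)3·CHCl3 (2.5 mol %), chiral BINOL-derived phosphoramidite L* with a C2-symmetric 2,5-diarylpyrrolidine amine (10 mol %), toluene, 25 °C, slow addition of 6
Reagents that add atoms: none
Why: Proposed new method: Pd(0) should ionise the allylic carbonate of 6 to a 2-substituted π-allyl cation, the released tert-butoxide (after loss of CO2) should remove the C–H α to the ester to give a zwitterionic methoxycarbonyl-TMM–Pd complex, its ester-stabilised carbon should add reversibly to the aldehyde carbon of 2 (C2–C3), and the resulting alkoxide should attack a CH2 terminus of the π-allyl anti to Pd to form O1–C5 and release Pd(0). The closest known reaction types are the Pd/phosphoramidite-catalysed asymmetric [3+2] cycloaddition of the silyl-derived parent TMM with aryl aldehydes to 2-aryl-4-methylene-oxolanes and the generation of acceptor-substituted TMM–Pd species by deprotonation of 2-(acceptor-methyl)allyl carbonates. The oxolane closes in a 5-exo-tet sense at C5 (Pd departs outside the ring), and because the allyl termini C5 and C7′ are equivalent, attack at either gives the same ring with the other left as the exocyclic methylene. C2 is set by the chiral ligand on Pd, which selects one aldehyde face in the reversible addition and irreversible ring closure, and C3 should end trans to the aryl group because the trans transition state and product are less strained and the α-ester C3–H can equilibrate under the basic conditions. The step needs the ester-bearing carbon, not a CH2, to be the nucleophilic TMM terminus, which charge localisation α to the ester secures, and it needs carbonyl addition to outrun self-allylation of the donor, which slow addition of 6 favours.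

**Step 5**
Reactants: 7 methyl (2S,3S)-2-{3-methoxy-4-[(triisopropylsilyl)oxy]phenyl}-4-methylideneoxolane-3-carboxylate
Product: 8 [(2S,3R)-2-{3-methoxy-4-[(triisopropylsilyl)oxy]phenyl}-4-methylideneoxolan-3-yl]methanol
Conditions: DIBAL-H (2.5 equiv), CH2Cl2, −78 → −20 °C; Rochelle salt work-up
Reagents that add atoms: none
Why: Hydride reduction of the ester to the primary alcohol at low temperature should leave the exocyclic alkene, the aryl TIPS ether and the C2/C3 configuration untouched (the descriptor at C3 changes from S to R only through CIP priorities).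

**Step 6**
Reactants: 8 [(2S,3R)-2-{3-methoxy-4-[(triisopropylsilyl)oxy]phenyl}-4-methylideneoxolan-3-yl]methanol
Product: 9 tert-butyl{[(2S,3R)-2-{3-methoxy-4-[(triisopropylsilyl)oxy]phenyl}-4-methylideneoxolan-3-yl]methoxy}dimethylsilane
Conditions: TBSCl, imidazole, DMF, 0 °C → rt
Reagents that add atoms: tert-butyldimethylsilyl chloride, CC(C)(C)[Si](C)(C)Cl
Why: Silylation of the primary alcohol removes the free OH before hydroboration and makes the C3 arm a larger shield for the β-face of the exocyclic alkene.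

**Step 7**
Reactants: 10 4-bromo-2-methoxyphenol; 11 (4S)-4-benzyl-3-(chloroacetyl)-1,3-oxazolidin-2-one
Product: 12 (4S)-4-benzyl-3-[(4-bromo-2-methoxyphenoxy)acetyl]-1,3-oxazolidin-2-one
Conditions: K2CO3, NaI (cat.), acetone, rt
Reagents that add atoms: none
Why: Williamson etherification of the phenoxide at the highly SN2-active α-chloro-imide carbon should install the aryloxyacetyl (glycolate) unit directly on the auxiliary; the aryl bromide is inert here.

**Step 8**
Reactants: 12 (4S)-4-benzyl-3-[(4-bromo-2-methoxyphenoxy)acetyl]-1,3-oxazolidin-2-one; 2 3-methoxy-4-[(triisopropylsilyl)oxy]benzaldehyde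
Product: 14 (4S)-4-benzyl-3-[(2S,3R)-2-(4-bromo-2-methoxyphenoxy)-3-hydroxy-3-{3-methoxy-4-[(triisopropylsilyl)oxy]phenyl}propanoyl]-1,3-oxazolidin-2-one, via dibutylboron Z-enolate 13 (not isolated)
Conditions: Bu2BOTf, i-Pr2NEt, CH2Cl2, −78 → 0 °C; then 2, −78 → 0 °C; pH 7 buffer, MeOH, H2O2
Reagents that add atoms: none
Why: Evans syn-aldol reaction of the Z-boron glycolate enolate through a Zimmerman–Traxler chair should set both C8″ and C7″ under control of the (S)-benzyl auxiliary, giving the syn (threo) adduct that becomes (7″R,8″R).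

**Step 9**
Reactants: 14 (4S)-4-benzyl-3-[(2S,3R)-2-(4-bromo-2-methoxyphenoxy)-3-hydroxy-3-{3-methoxy-4-[(triisopropylsilyl)oxy]phenyl}propanoyl]-1,3-oxazolidin-2-one
Product: 15 (1R,2R)-2-(4-bromo-2-methoxyphenoxy)-1-{3-methoxy-4-[(triisopropylsilyl)oxy]phenyl}propane-1,3-diol (threo)
Conditions: LiBH4, THF, H2O (1 equiv), 0 °C
Reagents that add atoms: none
Why: Reductive cleavage of the N-acyl oxazolidinone with LiBH4 should give the primary alcohol without epimerisation and without touching the aryl bromide or the silyl ether.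

**Step 10**
Reactants: 15 (1R,2R)-2-(4-bromo-2-methoxyphenoxy)-1-{3-methoxy-4-[(triisopropylsilyl)oxy]phenyl}propane-1,3-diol
Product: 16 (1R,2R)-2-(4-bromo-2-methoxyphenoxy)-1,3-bis{[tert-butyl(dimethyl)silyl]oxy}-1-{3-methoxy-4-[(triisopropylsilyl)oxy]phenyl}propane
Conditions: TBSOTf, 2,6-lutidine, CH2Cl2, −78 → 0 °C
Reagents that add atoms: tert-butyldimethylsilyl trifluoromethanesulfonate, CC(C)(C)[Si](C)(C)OS(=O)(=O)C(F)(F)F
Why: Bis-silylation of the primary and the benzylic secondary alcohol under buffered conditions protects the diol for the basic coupling and allows a single fluoride deprotection at the end.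

**Step 11**
Reactants: 9 tert-butyl{[(2S,3R)-2-{3-methoxy-4-[(triisopropylsilyl)oxy]phenyl}-4-methylideneoxolan-3-yl]methoxy}dimethylsilane; 16 (1R,2R)-2-(4-bromo-2-methoxyphenoxy)-1,3-bis{[tert-butyl(dimethyl)silyl]oxy}-1-{3-methoxy-4-[(triisopropylsilyl)oxy]phenyl}propane
Product: 18 pentasilyl ether of the target (oxolane 2S,3R,4R; side chain 7″R,8″R; both phenols as TIPS ethers; the three aliphatic hydroxyls as TBS ethers), via B-alkyl-9-BBN adduct 17 (not isolated)
Conditions: 9-BBN, THF, 0 °C → rt; then 16, Pd(dppf)Cl2 (5 mol %), aq. K3PO4, DMF, 60 °C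
Reagents that add atoms: none
Why: 9-BBN should add to the exocyclic C4=C7′ alkene from the face opposite the adjacent C3 CH2OTBS arm, putting boron on C7′ and hydrogen on C4 so that the new C4 centre (R) is cis to the C3 arm, and the primary alkylborane should then undergo B-alkyl Suzuki–Miyaura coupling with the aryl bromide with C4 untouched.

**Step 12**
Reactants: 18 pentasilyl ether of the target
Product: 19 4-[(2S,3R,4R)-4-{4-[(1R,2R)-1,3-dihydroxy-1-(4-hydroxy-3-methoxyphenyl)propan-2-yl]oxy-3-methoxybenzyl}-3-(hydroxymethyl)oxolan-2-yl]-2-methoxyphenol (target)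
Conditions: TBAF, AcOH, THF, 0 °C → rt
Reagents that add atoms: none
Why: Acetic-acid-buffered fluoride should cleave the two aryl TIPS and three alkyl TBS ethers in one operation without acid (no benzylic ionisation at C2 or C7″) and without strongly basic phenoxide chemistry; no stereocentre is affected.

**Compound list**

1 | vanillin (4-hydroxy-3-methoxybenzaldehyde) | COc1cc(C=O)ccc1O | starting material
2 | 3-methoxy-4-[(triisopropylsilyl)oxy]benzaldehyde | COc1cc(C=O)ccc1O[Si](C(C)C)(C(C)C)C(C)C | intermediate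
3 | monomethyl itaconate (4-methoxy-2-methylidene-4-oxobutanoic acid) | COC(=O)CC(=C)C(=O)O | starting material
4 | mixed isobutyl carbonic anhydride of 3 | COC(=O)CC(=C)C(=O)OC(=O)OCC(C)C | intermediate
5 | methyl 3-(hydroxymethyl)but-3-enoate | COC(=O)CC(=C)CO | intermediate
6 | methyl 3-{[(tert-butoxycarbonyl)oxy]methyl}but-3-enoate | COC(=O)CC(=C)COC(=O)OC(C)(C)C | intermediate
7 | methyl (2S,3S)-2-{3-methoxy-4-[(triisopropylsilyl)oxy]phenyl}-4-methylideneoxolane-3-carboxylate | C=C1CO[C@H](c2ccc(O[Si](C(C)C)(C(C)C)C(C)C)c(OC)c2)[C@H]1C(=O)OC | intermediate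
8 | [(2S,3R)-2-{3-methoxy-4-[(triisopropylsilyl)oxy]phenyl}-4-methylideneoxolan-3-yl]methanol | C=C1CO[C@H](c2ccc(O[Si](C(C)C)(C(C)C)C(C)C)c(OC)c2)[C@H]1CO | intermediate
9 | tert-butyl{[(2S,3R)-2-{3-methoxy-4-[(triisopropylsilyl)oxy]phenyl}-4-methylideneoxolan-3-yl]methoxy}dimethylsilane | C=C1CO[C@H](c2ccc(O[Si](C(C)C)(C(C)C)C(C)C)c(OC)c2)[C@H]1CO[Si](C)(C)C(C)(C)C | intermediate
10 | 4-bromo-2-methoxyphenol | COc1cc(Br)ccc1O | starting material
11 | (4S)-4-benzyl-3-(chloroacetyl)-1,3-oxazolidin-2-one | O=C(CCl)N1[C@@H](Cc2ccccc2)COC1=O | starting material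
12 | (4S)-4-benzyl-3-[(4-bromo-2-methoxyphenoxy)acetyl]-1,3-oxazolidin-2-one | COc1cc(Br)ccc1OCC(=O)N1[C@@H](Cc2ccccc2)COC1=O | intermediate
13 | dibutylboron Z-enolate of 12 | CCCCB(CCCC)O/C(=C\Oc1ccc(Br)cc1OC)N1[C@@H](Cc2ccccc2)COC1=O | intermediate
14 | (4S)-4-benzyl-3-[(2S,3R)-2-(4-bromo-2-methoxyphenoxy)-3-hydroxy-3-{3-methoxy-4-[(triisopropylsilyl)oxy]phenyl}propanoyl]-1,3-oxazolidin-2-one | COc1cc([C@@H](O)[C@@H](C(=O)N2[C@@H](Cc3ccccc3)COC2=O)Oc2ccc(Br)cc2OC)ccc1O[Si](C(C)C)(C(C)C)C(C)C | intermediate
15 | (1R,2R)-2-(4-bromo-2-methoxyphenoxy)-1-{3-methoxy-4-[(triisopropylsilyl)oxy]phenyl}propane-1,3-diol | COc1cc([C@@H](O)[C@@H](CO)Oc2ccc(Br)cc2OC)ccc1O[Si](C(C)C)(C(C)C)C(C)C | intermediate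
16 | (1R,2R)-2-(4-bromo-2-methoxyphenoxy)-1,3-bis{[tert-butyl(dimethyl)silyl]oxy}-1-{3-methoxy-4-[(triisopropylsilyl)oxy]phenyl}propane | COc1cc([C@@H](O[Si](C)(C)C(C)(C)C)[C@@H](CO[Si](C)(C)C(C)(C)C)Oc2ccc(Br)cc2OC)ccc1O[Si](C(C)C)(C(C)C)C(C)C | intermediate
17 | 9-{[(2S,3R,4R)-3-({[tert-butyl(dimethyl)silyl]oxy}methyl)-2-{3-methoxy-4-[(triisopropylsilyl)oxy]phenyl}oxolan-4-yl]methyl}-9-borabicyclo[3.3.1]nonane | C1CCC2CCCC1B2C[C@H]3CO[C@H](c4ccc(O[Si](C(C)C)(C(C)C)C(C)C)c(OC)c4)[C@H]3CO[Si](C)(C)C(C)(C)C | intermediate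
18 | pentasilyl ether of the target: (2S,3R,4R)-oxolane with 3-CH2OTBS and 2-(3-methoxy-4-TIPSO-phenyl); 4-benzyl group bearing 3-OMe and the 4-O-[(1R,2R)-1,3-bis(TBSO)-1-(3-methoxy-4-TIPSO-phenyl)propan-2-yl] ether | COc1cc([C@@H](O[Si](C)(C)C(C)(C)C)[C@@H](CO[Si](C)(C)C(C)(C)C)Oc2ccc(C[C@H]3CO[C@H](c4ccc(O[Si](C(C)C)(C(C)C)C(C)C)c(OC)c4)[C@H]3CO[Si](C)(C)C(C)(C)C)cc2OC)ccc1O[Si](C(C)C)(C(C)C)C(C)C | intermediate
19 | 4-[(2S,3R,4R)-4-{4-[(1R,2R)-1,3-dihydroxy-1-(4-hydroxy-3-methoxyphenyl)propan-2-yl]oxy-3-methoxybenzyl}-3-(hydroxymethyl)oxolan-2-yl]-2-methoxyphenol | COc1cc([C@@H](O)[C@@H](CO)Oc2ccc(C[C@H]3CO[C@H](c4ccc(O)c(OC)c4)[C@H]3CO)cc2OC)ccc1O | target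

**Step count and risks**

Total step count: 12. Longest linear sequence: 7 steps (3 → 5 → 6 → 7 → 8 → 9 → 18 → 19).

Steps most likely to fail:

1. Step 4 (Proposed new method). The ester-substituted TMM may oligomerise faster than it adds to the electron-rich aldehyde, enantioface selection may be poor, or the exocyclic alkene may migrate into conjugation with the ester under the basic conditions. The fallback uses known chemistry, sets out from 2 and returns at 9. N-Acylation of (S)-4-benzyl-1,3-oxazolidin-2-one with 3-methylbut-2-enoyl chloride (n-BuLi, THF, −78 °C) gives (4S)-4-benzyl-3-(3-methylbut-2-enoyl)-1,3-oxazolidin-2-one F1. Its dibutylboron dienolate (Bu2BOTf, Et3N, CH2Cl2) should react with 2 at the α-carbon (deconjugative Evans syn-aldol) to give the α-isopropenyl syn-aldol imide F2. LiBH4 then gives the (1S,2R)-diol F3, and selective silylation of the primary hydroxyl (TBSCl, imidazole) gives the mono-TBS ether F4. Allylic hydroxylation of the isopropenyl methyl group (cat. SeO2, t-BuOOH, CH2Cl2) gives the 2-(hydroxymethyl)allyl diol F5. Mitsunobu cyclodehydration (PPh3, DIAD, THF) activates the primary allylic alcohol, and the benzylic oxygen displaces it with retention at C2 (SN2 and SN2′ give the same ring because the allyl termini are equivalent), closing the same O1–C5 bond to give 9.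

2. Step 11. The β-branched B-alkyl-9-BBN may transmetalate slowly, so that protodeboronation and reduction of 16 compete, and facial selectivity in the hydroboration may be incomplete with no chance to purify before coupling. The fallback sets out from 9 and returns at 18. Hydroboration with 9-BBN followed by oxidation (NaBO3·4H2O) gives the primary alcohol F6, which is purified to the 3,4-cis isomer. Appel iodination (I2, PPh3, imidazole) gives the iodide F7. Zinc insertion (Zn dust, LiCl, THF) gives the alkylzinc iodide F8, which is joined to 16 by Negishi coupling (Pd(OAc)2, SPhos, THF/NMP) to give 18.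

3. Step 7. The phenoxide may attack the exocyclic imide carbonyl (acyl transfer with loss of the auxiliary) in competition with SN2 displacement at the chloromethyl carbon. The fallback sets out from 10 and returns at 12, forming the ether bond first and the N-acyl bond last. Alkylation of 10 with bromoacetic acid (aq. NaOH, reflux, then acid) gives (4-bromo-2-methoxyphenoxy)acetic acid F9. Its pivaloyl mixed anhydride (PivCl, Et3N, THF, −20 °C) then acylates (S)-4-benzyl-1,3-oxazolidin-2-one (LiCl) to give 12.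

**Further compounds**

F1 | step 4 | (4S)-4-benzyl-3-(3-methylbut-2-enoyl)-1,3-oxazolidin-2-one | CC(C)=CC(=O)N1[C@@H](Cc2ccccc2)COC1=O
F2 | step 4 | (4S)-4-benzyl-3-[(2S)-2-{(S)-hydroxy[3-methoxy-4-(triisopropylsilyloxy)phenyl]methyl}-3-methylbut-3-enoyl]-1,3-oxazolidin-2-one | O=C(N1[C@@H](Cc2ccccc2)COC1=O)[C@@H](C(C)=C)[C@H](O)c1ccc(O[Si](C(C)C)(C(C)C)C(C)C)c(OC)c1
F3 | step 4 | (1S,2R)-1-[3-methoxy-4-(triisopropylsilyloxy)phenyl]-2-(prop-1-en-2-yl)propane-1,3-diol | OC[C@@H](C(C)=C)[C@H](O)c1ccc(O[Si](C(C)C)(C(C)C)C(C)C)c(OC)c1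
F4 | step 4 | (1S,2R)-2-({[tert-butyl(dimethyl)silyl]oxy}methyl)-1-[3-methoxy-4-(triisopropylsilyloxy)phenyl]-3-methylbut-3-en-1-ol | CC(C)(C)[Si](C)(C)OC[C@@H](C(C)=C)[C@H](O)c1ccc(O[Si](C(C)C)(C(C)C)C(C)C)c(OC)c1
F5 | step 4 | (1S,2R)-2-({[tert-butyl(dimethyl)silyl]oxy}methyl)-1-[3-methoxy-4-(triisopropylsilyloxy)phenyl]-3-methylidenebutane-1,4-diol | CC(C)(C)[Si](C)(C)OC[C@@H](C(=C)CO)[C@H](O)c1ccc(O[Si](C(C)C)(C(C)C)C(C)C)c(OC)c1
F6 | step 11 | [(2S,3R,4S)-3-({[tert-butyl(dimethyl)silyl]oxy}methyl)-2-[3-methoxy-4-(triisopropylsilyloxy)phenyl]oxolan-4-yl]methanol (3,4-cis; oxolane numbered as in the target) | OC[C@H]1CO[C@H](c2ccc(O[Si](C(C)C)(C(C)C)C(C)C)c(OC)c2)[C@H]1CO[Si](C)(C)C(C)(C)C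
F7 | step 11 | tert-butyl{[(2S,3R,4R)-4-(iodomethyl)-2-[3-methoxy-4-(triisopropylsilyloxy)phenyl]oxolan-3-yl]methoxy}dimethylsilane | IC[C@H]1CO[C@H](c2ccc(O[Si](C(C)C)(C(C)C)C(C)C)c(OC)c2)[C@H]1CO[Si](C)(C)C(C)(C)C
F8 | step 11 | {[(2S,3R,4R)-3-({[tert-butyl(dimethyl)silyl]oxy}methyl)-2-[3-methoxy-4-(triisopropylsilyloxy)phenyl]oxolan-4-yl]methyl}zinc iodide | I[Zn]C[C@H]1CO[C@H](c2ccc(O[Si](C(C)C)(C(C)C)C(C)C)c(OC)c2)[C@H]1CO[Si](C)(C)C(C)(C)C
F9 | step 7 | (4-bromo-2-methoxyphenoxy)acetic acid | COc1cc(Br)ccc1OCC(=O)O
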